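**Assumption:** The target SMILES is the (R)-carbinol of the shikonin series, acylated with isobutyric acid. Naphthazarin tautomerism makes C2 and C3 (and C6 and C7) equivalent, so the regiochemistry of side-chain attachment is not an issue.

## Retrosynthetic overview
1. Isobutylshikonin comes from O-acylation of (R)-shikonin (Steglich), which keeps the ester away from the harsher earlier steps.
2. (R)-Shikonin comes from oxidation of the leuco adduct formed by an enantioselective, dearomative Marschalk-type hydroxyalkylation of symmetric leuco-naphthazarin with 4-methylpent-3-enal. C2 attack breaks the D2h symmetry of the arene and sets the carbinol centre.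
3. Leuco-naphthazarin comes from dithionite reduction of naphthazarin, which is made in one step from hydroquinone and maleic anhydride by double Friedel–Crafts acylation. The aldehyde comes from oxidation of 4-methylpent-3-en-1-ol.
4. Only one ring is formed: the quinone ring in Step 1. The stereocentre is set in Step 4.

## Route

**Step 1**
Reactants: 1 hydroquinone; 2 maleic anhydride
Product: 3 naphthazarin (5,8-dihydroxy-1,4-naphthoquinone)
Conditions: AlCl3/NaCl melt, 180 °C, 20 min; then aq. HCl work-up
Reagents that add atoms: none
Why: Double Friedel–Crafts acylation (Zahn-type melt) of hydroquinone by the anhydride, with ring closure, builds the quinone ring in one operation; C6H6O2 + C4H2O3 − H2O = C10H6O4. The OH groups end up peri to the carbonyls.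

**Step 2**
Reactants: 4 4-methylpent-3-en-1-ol
Product: 5 4-methylpent-3-enal
Conditions: Dess–Martin periodinane, NaHCO3, CH2Cl2, 0 °C; use the aldehyde immediately
Reagents that add atoms: none
Why: Buffered, mild oxidation of a primary alcohol to the aldehyde avoids migration of the alkene into conjugation and leaves the trisubstituted alkene untouched.

**Step 3**
Reactants: 3 naphthazarin
Product: 6 leuco-naphthazarin (1,4,5,8-tetrahydroxynaphthalene)
Conditions: Na2S2O4, EtOAc/H2O, rt, 15 min, under Ar; separate the organic layer, dry (Na2SO4) and use the solution directly
Reagents that add atoms: none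
Why: Dithionite reduction of the quinone gives the electron-rich bis-enol/hydroquinone form (C10H6O4 + 2 H = C10H8O4). Washing it out of the aqueous phase removes excess dithionite, which would otherwise reduce the aldehyde or the later adduct.

**Step 4**
Reactants: 6 leuco-naphthazarin (1.25 equiv); 5 4-methylpent-3-enal (limiting)
Product: 7 leuco adduct, (R)-2-(1-hydroxy-4-methylpent-3-enyl)naphthalene-1,4,5,8-tetrol, CC(C)=CC[C@@H](O)c1cc(O)c2c(O)ccc(O)c2c1O
Conditions: chiral BINOL-derived phosphoric acid (e.g. TRIP, 10 mol%), PhMe/THF, 4 Å MS, −20 °C, Ar
Reagents that add atoms: none
Why: Proposed new method: the electron-rich bis-enol 6 (in equilibrium with its keto tautomer) attacks the aldehyde through C2 in a dearomative aldol-type addition, and tautomerisation rearomatises the ring. The bifunctional phosphoric acid binds the aldehyde C=O through P–OH and a peri-OH of 6 through P=O, giving a closed, Zimmerman–Traxler-like transition state that sets the carbinol configuration. The catalyst enantiomer is chosen to give (R). The closest known reactions are the Marschalk hydroxyalkylation of leuco-quinones and phosphoric-acid-catalysed ortho-hydroxyalkylation (Friedel–Crafts) of naphthols. Limiting aldehyde and a neutral, non-basic medium suppress bis-alkylation and ionisation to the o-quinone methide (which would lead to deoxyshikonin).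

**Step 5**
Reactants: 7 leuco adduct
Product: 8 (R)-shikonin, CC(C)=CC[C@@H](O)C1=CC(=O)c2c(O)ccc(O)c2C1=O
Conditions: air (O2), EtOAc/pH 7 phosphate buffer, rt, 1 h
Reagents that add atoms: none
Why: Air oxidation of the electron-rich leuco-naphthazarin restores the naphthazarin quinone (C16H18O5 − 2 H = C16H16O5). These are mild, neutral conditions that do not touch the secondary carbinol or the alkene, so the stereocentre is not affected.

**Step 6**
Reactants: 8 (R)-shikonin; 9 isobutyric acid
Product: 10 isobutylshikonin (target)
Conditions: DCC, DMAP (0.1 equiv), CH2Cl2, 0 °C to rt
Reagents that add atoms: isobutyric acid, CC(C)C(=O)O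
Why: Steglich esterification acylates the free secondary carbinol. The peri-phenols are hydrogen-bonded to the quinone carbonyls and do not react. The C–O bond at the stereocentre is not broken, so (R) is retained; C16H16O5 + C4H8O2 − H2O = C20H22O6.

## Compound list
1 | hydroquinone | Oc1ccc(O)cc1 | starting material
2 | maleic anhydride | O=C1C=CC(=O)O1 | starting material
3 | naphthazarin | O=C1C=CC(=O)c2c(O)ccc(O)c12 | intermediate
4 | 4-methylpent-3-en-1-ol | CC(C)=CCCO | starting material
5 | 4-methylpent-3-enal | CC(C)=CCC=O | intermediate
6 | leuco-naphthazarin (1,4,5,8-tetrahydroxynaphthalene) | Oc1ccc(O)c2c(O)ccc(O)c12 | intermediate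
7 | (R)-2-(1-hydroxy-4-methylpent-3-enyl)naphthalene-1,4,5,8-tetrol (leuco adduct) | CC(C)=CC[C@@H](O)c1cc(O)c2c(O)ccc(O)c2c1O | intermediate
8 | (R)-shikonin | CC(C)=CC[C@@H](O)C1=CC(=O)c2c(O)ccc(O)c2C1=O | intermediate
9 | isobutyric acid | CC(C)C(=O)O | starting material
10 | (R)-isobutylshikonin | CC(C)=CC[C@@H](OC(=O)C(C)C)C1=CC(=O)c2c(O)ccc(O)c2C1=O | target

**Total steps:** 6. **Longest linear sequence:** 5 (Step 1 → 3 → 4 → 5 → 6); the aldehyde is made in one convergent step (Step 2).

## Three steps most likely to fail
1. **Step 4 (enantioselective hydroxyalkylation).** Risks are low ee, bis-alkylation, o-quinone methide formation with reduction to deoxyshikonin, and isomerisation of the aldehyde.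
   - Fallback: run a racemic Marschalk reaction (Na2S2O4, aq. NaOH, 5, then air) on 3 to give (±)-8, then a lipase kinetic resolution with vinyl isobutyrate (CAL-B or Burkholderia cepacia lipase, expected to acylate the (R)-alcohol). This gives 10 directly, and the unreacted (S)-alcohol is separated.
2. **Step 1 (AlCl3/NaCl melt).** Yields are modest and the conditions are harsh.
   - Fallback: prepare naphthazarin by the 1,5-dinitronaphthalene/oleum/sulfur route, or use commercial naphthazarin.
3. **Step 6 (acylation).** Risks are partial racemisation through benzylic ionisation and acylation of the phenols.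
   - Fallback: lipase-catalysed acylation of 8 with vinyl isobutyrate under neutral conditions, which avoids DCC/DMAP.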